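**Retrosynthetic overview**
1. Target 22 ⇐ acid 19 (O-methylation; silyl ether → acetate). The handle is the γ,δ-unsaturated ester C19(=O)–C4–C5–C10=C1 held inside ring A.
2. Key cut C4–C5: a lactone-to-carbocycle Ireland–Claisen rearrangement of δ-lactone 16 (C19 acyl on the C1 carbinol oxygen, C2–C3 tether). It closes ring A last, makes quaternary C4 and C5 as a pair from the one carbinol centre C1, and leaves the alkene at C1=C10.
3. 16 ⇐ keto ester 14 (CBS reduction sets C1, then lactonisation) ⇐ divinyl ketone 12 + propanoate silyl ketene acetal ⇐ enol triflate 10 + CO + vinylstannane.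
4. Ring B with C8/C9 ⇐ 2-methylcyclohex-2-enone: Cu-catalysed asymmetric methyl addition (C8), then anti Mukaiyama–Michael addition to methyl vinyl ketone (quaternary C9, methyls cis); side chain by HWE/DIBAL.
5. Ring order: ring B from the starting material; temporary lactone ring in step 9; ring A in step 10.

Key step: step 10

Remark on labels: halimane numbering is used throughout. Ring A = C1–C2–C3–C4–C5–C10, ring B = C5–C6–C7–C8–C9–C10, C4 = quaternary ester carbon, C19 = its carbonyl carbon, C11–C15 = side chain. The target is (4S,5R,8R,9S), 13E.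
Assumption: in step 1 the phosphoramidite enantiomer is the one that gives the (3R) centre; the sense is checked once on 2,3-dimethylcyclohexanone obtained by hydrolysis of 3.

Step 1
Reactants: 1 2-methylcyclohex-2-en-1-one
Product: 3 trimethyl{[(3R)-2,3-dimethylcyclohex-1-en-1-yl]oxy}silane, via dimethylaluminium enolate 2 (not isolated)
Conditions: Me3Al, CuTC (2 mol %), chiral BINOL-derived phosphoramidite L* (4 mol %), Et2O, −30 °C; then TMSOTf, −30 → 0 °C
Reagents that add atoms: trimethylaluminium C[Al](C)C; trimethylsilyl trifluoromethanesulfonate C[Si](C)(C)OS(=O)(=O)C(F)(F)F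
Why: Copper-catalysed asymmetric conjugate addition of Me3Al is the established way to add methyl to this sluggish α-substituted enone; the chiral copper complex selects the enone face and sets C8 (R), and O-silylation of the aluminium enolate fixes the tetrasubstituted enol ether needed for step 2.

Step 2
Reactants: 3 trimethyl{[(3R)-2,3-dimethylcyclohex-1-en-1-yl]oxy}silane; 4 but-3-en-2-one
Product: 5 (2S,3R)-2,3-dimethyl-2-(3-oxobutyl)cyclohexan-1-one
Conditions: TiCl4, CH2Cl2, −78 °C; aq. NaHCO3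
Reagents that add atoms: none
Why: Mukaiyama–Michael addition in which TiCl4-activated methyl vinyl ketone is attacked on the face anti to the pseudoaxial C8 methyl (the sense known from Robinson annulations of 2,3-dimethylcyclohexanone), which sets quaternary C9 (S) with the two methyls cis, while −78 °C prevents aldol closure of the 1,5-diketone.

Step 3
Reactants: 5 (2S,3R)-2,3-dimethyl-2-(3-oxobutyl)cyclohexan-1-one; 6 triethyl phosphonoacetate
Product: 7 ethyl (2E)-5-[(1S,2R)-1,2-dimethyl-6-oxocyclohexyl]-3-methylpent-2-enoate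
Conditions: NaH, THF, 0 → 40 °C
Reagents that add atoms: none
Why: Horner–Wadsworth–Emmons olefination occurs only at the unhindered methyl ketone because the ring ketone is flanked by quaternary C9, and the stabilised phosphonate anion should favour the (E)-enoate with the larger CH2 group trans to the ester (any Z isomer is removed by chromatography).

Step 4
Reactants: 7 ethyl (2E)-5-[(1S,2R)-1,2-dimethyl-6-oxocyclohexyl]-3-methylpent-2-enoate
Product: 8 ethyl (2E)-5-[(1S,6R)-1,6-dimethyl-2-(trifluoromethanesulfonyloxy)cyclohex-2-en-1-yl]-3-methylpent-2-enoate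
Conditions: Tf2O, 2,6-di-tert-butyl-4-methylpyridine, CH2Cl2, 0 °C → rt
Reagents that add atoms: trifluoromethanesulfonic anhydride O=S(=O)(OS(=O)(=O)C(F)(F)F)C(F)(F)F
Why: Enol triflate formation under non-basic conditions can only enolise toward C5 because C9 is quaternary, leaves the enoate (with its acidic γ-hydrogens) untouched, and masks the ketone before the hydride step.

Step 5
Reactants: 8 ethyl (2E)-5-[(1S,6R)-1,6-dimethyl-2-(trifluoromethanesulfonyloxy)cyclohex-2-en-1-yl]-3-methylpent-2-enoate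
Product: 9 (5R,6S)-6-[(3E)-5-hydroxy-3-methylpent-3-en-1-yl]-5,6-dimethylcyclohex-1-en-1-yl trifluoromethanesulfonate
Conditions: DIBAL-H (2.5 equiv), CH2Cl2, −78 °C; Rochelle salt
Reagents that add atoms: none
Why: DIBAL-H 1,2-reduction of the α,β-unsaturated ester to the allylic alcohol at −78 °C, a temperature at which the alkenyl triflate and the alkene geometry are retained.

Step 6
Reactants: 9 (5R,6S)-6-[(3E)-5-hydroxy-3-methylpent-3-en-1-yl]-5,6-dimethylcyclohex-1-en-1-yl trifluoromethanesulfonate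
Product: 10 (5R,6S)-6-{(3E)-5-[(tert-butyldiphenylsilyl)oxy]-3-methylpent-3-en-1-yl}-5,6-dimethylcyclohex-1-en-1-yl trifluoromethanesulfonate
Conditions: TBDPSCl, imidazole, DMF, rt
Reagents that add atoms: tert-butyl(chloro)diphenylsilane CC(C)(C)[Si](Cl)(c1ccccc1)c1ccccc1
Why: Silylation of the primary allylic alcohol gives an ether that withstands the Lewis acid of step 8, the mild acid of step 9 and the amide base of step 10, none of which an allylic acetate would survive.

Step 7
Reactants: 10 (5R,6S)-6-{(3E)-5-[(tert-butyldiphenylsilyl)oxy]-3-methylpent-3-en-1-yl}-5,6-dimethylcyclohex-1-en-1-yl trifluoromethanesulfonate; 11 tributyl(vinyl)stannane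
Product: 12 1-[(5R,6S)-6-{(3E)-5-[(tert-butyldiphenylsilyl)oxy]-3-methylpent-3-en-1-yl}-5,6-dimethylcyclohex-1-en-1-yl]prop-2-en-1-one
Conditions: CO (1 atm), Pd(PPh3)4 (3 mol %), LiCl, THF, 55 °C
Reagents that add atoms: carbon monoxide [C-]#[O+]
Why: Carbonylative Stille coupling (LiCl-assisted oxidative addition of the alkenyl triflate, CO insertion, vinyl transfer) is established for cyclohexenyl triflates and gives the cross-conjugated divinyl ketone that carries C1, C2 and C3.

Step 8
Reactants: 12 1-[(5R,6S)-6-{(3E)-5-[(tert-butyldiphenylsilyl)oxy]-3-methylpent-3-en-1-yl}-5,6-dimethylcyclohex-1-en-1-yl]prop-2-en-1-one; 13 1-methoxy-1-(trimethylsilyloxy)prop-1-ene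
Product: 14 methyl 5-[(5R,6S)-6-{(3E)-5-[(tert-butyldiphenylsilyl)oxy]-3-methylpent-3-en-1-yl}-5,6-dimethylcyclohex-1-en-1-yl]-2-methyl-5-oxopentanoate (both C4 epimers)
Conditions: TiCl4, CH2Cl2, −78 °C; aq. NaHCO3
Reagents that add atoms: none
Why: Mukaiyama–Michael addition of the propanoate ketene acetal occurs at the unsubstituted vinyl terminus C3 and not at the β-substituted ring terminus C5 shielded by C9; the C4 configuration is left unset on purpose because C4 becomes sp2 in step 10, and −78 °C keeps Nazarov cyclisation of the dienone from competing.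

Step 9
Reactants: 14 methyl 5-[(5R,6S)-6-{(3E)-5-[(tert-butyldiphenylsilyl)oxy]-3-methylpent-3-en-1-yl}-5,6-dimethylcyclohex-1-en-1-yl]-2-methyl-5-oxopentanoate
Product: 16 (6R)-6-[(5R,6S)-6-{(3E)-5-[(tert-butyldiphenylsilyl)oxy]-3-methylpent-3-en-1-yl}-5,6-dimethylcyclohex-1-en-1-yl]-3-methyloxan-2-one (both C4 epimers), via hydroxy ester 15 (not isolated)
Conditions: (S)-Me-CBS (20 mol %), catecholborane, PhMe, −78 °C; MeOH; then PPTS (cat.), PhMe, 60 °C
Reagents that add atoms: none
Why: Corey–Bakshi–Shibata reduction in which the (S)-oxazaborolidine treats the branched cyclohexenyl group as the large substituent and the CH2 chain as the small one, which by the usual model gives the (R)-carbinol at C1 by 1,2-reduction under catalyst control, after which acid-catalysed lactonisation of the δ-hydroxy ester closes the six-membered lactone with loss of methanol.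

Step 10
Reactants: 16 (6R)-6-[(5R,6S)-6-{(3E)-5-[(tert-butyldiphenylsilyl)oxy]-3-methylpent-3-en-1-yl}-5,6-dimethylcyclohex-1-en-1-yl]-3-methyloxan-2-one
Product: 19 (1S,5S,6R,8aR)-5-{(3E)-5-[(tert-butyldiphenylsilyl)oxy]-3-methylpent-3-en-1-yl}-1,5,6-trimethyl-1,2,3,5,6,7,8,8a-octahydronaphthalene-1-carboxylic acid, via silyl ketene acetal 17 (not isolated), via trimethylsilyl ester 18 (not isolated)
Conditions: LDA, TMSCl/Et3N, THF, −78 °C → rt; then PhMe, 100 °C; 1 M HCl
Reagents that add atoms: none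
Why: Deprotonation of 16 at C4 (its only α-CH) with in-situ silylation gives cyclic silyl ketene acetal 17, whose geometry is fixed by the lactone ring; on heating, its O–C1–C10=C5 allyl vinyl ether unit undergoes the [3,3] shift that makes C4–C5, breaks C1–O and moves the alkene to C1=C10 (Ireland–Claisen rearrangement in its lactone-to-carbocycle form, as known for alkenyl-substituted lactones and 6-alkenyl-1,4-dioxan-2-ones). Ring A closes because the C2–C3 tether joins the two termini C1 and C4, so the six-membered carbocycle forms through a bicyclo[2.2.2]-like array in which only a boat transition state is possible. C5 is set by suprafacial transfer from the (R)-carbinol C1: with C2 held syn to C5 (required for the ring alkene), the C1–O bond lies on the ring-B alkene face anti to the axial C9 methyl, and C4 is delivered to that same face (5R). C4 is set by the fixed enolate geometry combined with the enforced boat, which eclipses C3 with H5 and the C4 methyl with C6 and so places the carboxyl trans to H5 (4S). No facial or endo/exo choice is left open, so the step needs only rate; the reactive rotamer puts just H1 against quaternary C9, and a trimethylsilyl ketene acetal tolerates the heating.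

Step 11
Reactants: 19 (1S,5S,6R,8aR)-5-{(3E)-5-[(tert-butyldiphenylsilyl)oxy]-3-methylpent-3-en-1-yl}-1,5,6-trimethyl-1,2,3,5,6,7,8,8a-octahydronaphthalene-1-carboxylic acid
Product: 20 methyl (1S,5S,6R,8aR)-5-{(3E)-5-[(tert-butyldiphenylsilyl)oxy]-3-methylpent-3-en-1-yl}-1,5,6-trimethyl-1,2,3,5,6,7,8,8a-octahydronaphthalene-1-carboxylate
Conditions: MeI, K2CO3, DMF, rt
Reagents that add atoms: iodomethane CI
Why: SN2 O-methylation of the potassium carboxylate is insensitive to the hindrance at the quaternary C4 acid and leaves the silyl ether and all stereocentres untouched.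

Step 12
Reactants: 20 methyl (1S,5S,6R,8aR)-5-{(3E)-5-[(tert-butyldiphenylsilyl)oxy]-3-methylpent-3-en-1-yl}-1,5,6-trimethyl-1,2,3,5,6,7,8,8a-octahydronaphthalene-1-carboxylate
Product: 22 methyl (1S,5S,6R,8aR)-5-[(3E)-5-acetoxy-3-methylpent-3-en-1-yl]-1,5,6-trimethyl-1,2,3,5,6,7,8,8a-octahydronaphthalene-1-carboxylate (CNP0209995.1), via allylic alcohol 21 (not isolated)
Conditions: TBAF, THF, 0 °C → rt; then Ac2O, DMAP (cat.), rt
Reagents that add atoms: acetic anhydride CC(=O)OC(C)=O
Why: Fluoride-induced desilylation followed by in-situ DMAP-catalysed acetylation of the primary allylic alkoxide; the hindered C4 methyl ester and all stereocentres are inert to both reagents.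

**Compound list**
1 | 2-methylcyclohex-2-en-1-one | CC1=CCCCC1=O | starting material
2 | dimethylaluminium (3R)-2,3-dimethylcyclohex-1-en-1-olate | C[C@@H]1CCCC(O[Al](C)C)=C1C | intermediate
3 | trimethyl{[(3R)-2,3-dimethylcyclohex-1-en-1-yl]oxy}silane | C[C@@H]1CCCC(O[Si](C)(C)C)=C1C | intermediate
4 | but-3-en-2-one (methyl vinyl ketone) | CC(=O)C=C | starting material
5 | (2S,3R)-2,3-dimethyl-2-(3-oxobutyl)cyclohexan-1-one | O=C1CCC[C@@H](C)[C@]1(C)CCC(C)=O | intermediate
6 | triethyl phosphonoacetate | CCOC(=O)CP(=O)(OCC)OCC | starting material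
7 | ethyl (2E)-5-[(1S,2R)-1,2-dimethyl-6-oxocyclohexyl]-3-methylpent-2-enoate | O=C1CCC[C@@H](C)[C@]1(C)CC/C(C)=C/C(=O)OCC | intermediate
8 | ethyl (2E)-5-[(1S,6R)-1,6-dimethyl-2-(trifluoromethanesulfonyloxy)cyclohex-2-en-1-yl]-3-methylpent-2-enoate | O=S(=O)(OC1=CCC[C@@H](C)[C@]1(C)CC/C(C)=C/C(=O)OCC)C(F)(F)F | intermediate
9 | (5R,6S)-6-[(3E)-5-hydroxy-3-methylpent-3-en-1-yl]-5,6-dimethylcyclohex-1-en-1-yl trifluoromethanesulfonate | O=S(=O)(OC1=CCC[C@@H](C)[C@]1(C)CC/C(C)=C/CO)C(F)(F)F | intermediate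
10 | (5R,6S)-6-{(3E)-5-[(tert-butyldiphenylsilyl)oxy]-3-methylpent-3-en-1-yl}-5,6-dimethylcyclohex-1-en-1-yl trifluoromethanesulfonate | O=S(=O)(OC1=CCC[C@@H](C)[C@]1(C)CC/C(C)=C/CO[Si](c2ccccc2)(c3ccccc3)C(C)(C)C)C(F)(F)F | intermediate
11 | tributyl(vinyl)stannane | C=C[Sn](CCCC)(CCCC)CCCC | starting material
12 | 1-[(5R,6S)-6-{(3E)-5-[(tert-butyldiphenylsilyl)oxy]-3-methylpent-3-en-1-yl}-5,6-dimethylcyclohex-1-en-1-yl]prop-2-en-1-one | C=CC(=O)C1=CCC[C@@H](C)[C@]1(C)CC/C(C)=C/CO[Si](c2ccccc2)(c3ccccc3)C(C)(C)C | intermediate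
13 | 1-methoxy-1-(trimethylsilyloxy)prop-1-ene | CC=C(OC)O[Si](C)(C)C | starting material
14 | methyl 5-[(5R,6S)-6-{(3E)-5-[(tert-butyldiphenylsilyl)oxy]-3-methylpent-3-en-1-yl}-5,6-dimethylcyclohex-1-en-1-yl]-2-methyl-5-oxopentanoate (C4 epimers) | COC(=O)C(C)CCC(=O)C1=CCC[C@@H](C)[C@]1(C)CC/C(C)=C/CO[Si](c2ccccc2)(c3ccccc3)C(C)(C)C | intermediate
15 | methyl (5R)-5-[(5R,6S)-6-{(3E)-5-[(tert-butyldiphenylsilyl)oxy]-3-methylpent-3-en-1-yl}-5,6-dimethylcyclohex-1-en-1-yl]-5-hydroxy-2-methylpentanoate (C4 epimers) | COC(=O)C(C)CC[C@@H](O)C1=CCC[C@@H](C)[C@]1(C)CC/C(C)=C/CO[Si](c2ccccc2)(c3ccccc3)C(C)(C)C | intermediate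
16 | (6R)-6-[(5R,6S)-6-{(3E)-5-[(tert-butyldiphenylsilyl)oxy]-3-methylpent-3-en-1-yl}-5,6-dimethylcyclohex-1-en-1-yl]-3-methyloxan-2-one (C4 epimers) | CC1CC[C@@H](OC1=O)C2=CCC[C@@H](C)[C@]2(C)CC/C(C)=C/CO[Si](c3ccccc3)(c4ccccc4)C(C)(C)C | intermediate
17 | {[(2R)-2-[(5R,6S)-6-{(3E)-5-[(tert-butyldiphenylsilyl)oxy]-3-methylpent-3-en-1-yl}-5,6-dimethylcyclohex-1-en-1-yl]-5-methyl-3,4-dihydro-2H-pyran-6-yl]oxy}trimethylsilane | CC1=C(O[Si](C)(C)C)O[C@H](CC1)C2=CCC[C@@H](C)[C@]2(C)CC/C(C)=C/CO[Si](c3ccccc3)(c4ccccc4)C(C)(C)C | intermediate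
18 | trimethylsilyl ester of acid 19 | C[Si](C)(C)OC(=O)[C@@]1(C)CCC=C2[C@H]1CC[C@@H](C)[C@]2(C)CC/C(C)=C/CO[Si](c3ccccc3)(c4ccccc4)C(C)(C)C | intermediate
19 | (1S,5S,6R,8aR)-5-{(3E)-5-[(tert-butyldiphenylsilyl)oxy]-3-methylpent-3-en-1-yl}-1,5,6-trimethyl-1,2,3,5,6,7,8,8a-octahydronaphthalene-1-carboxylic acid | OC(=O)[C@@]1(C)CCC=C2[C@H]1CC[C@@H](C)[C@]2(C)CC/C(C)=C/CO[Si](c3ccccc3)(c4ccccc4)C(C)(C)C | intermediate
20 | methyl (1S,5S,6R,8aR)-5-{(3E)-5-[(tert-butyldiphenylsilyl)oxy]-3-methylpent-3-en-1-yl}-1,5,6-trimethyl-1,2,3,5,6,7,8,8a-octahydronaphthalene-1-carboxylate | COC(=O)[C@@]1(C)CCC=C2[C@H]1CC[C@@H](C)[C@]2(C)CC/C(C)=C/CO[Si](c3ccccc3)(c4ccccc4)C(C)(C)C | intermediate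
21 | methyl (1S,5S,6R,8aR)-5-[(3E)-5-hydroxy-3-methylpent-3-en-1-yl]-1,5,6-trimethyl-1,2,3,5,6,7,8,8a-octahydronaphthalene-1-carboxylate | COC(=O)[C@@]1(C)CCC=C2[C@H]1CC[C@@H](C)[C@]2(C)CC/C(C)=C/CO | intermediate
22 | methyl (1S,5S,6R,8aR)-5-[(3E)-5-acetoxy-3-methylpent-3-en-1-yl]-1,5,6-trimethyl-1,2,3,5,6,7,8,8a-octahydronaphthalene-1-carboxylate | COC(=O)[C@@]1(C)CCC=C2[C@H]1CC[C@@H](C)[C@]2(C)CC/C(C)=C/COC(C)=O | target

**Step count and risk**
Total steps: 12. Longest linear sequence: 12 (steps 9 and 12 each combine two operations in one flask).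

Steps most likely to fail:

Step 10. The [3,3] shift through the strained bicyclic boat may be slower than loss of the silyl ketene acetal (C-silylation, reversion to the lactone, or ionisation of the allylic C1–O bond), so ring A would not close. The fallback sets out from 10 and returns at 19. Stille coupling of 10 with 11 without CO (Pd(PPh3)4, LiCl, THF, reflux) gives the 1-vinylcyclohexene, diene F1. A Diels–Alder reaction of diene F1 with commercial 2-methylpropenal is run at −78 °C with the (S)-diphenylprolinol-derived B-o-tolyl oxazaborolidinium triflimide, the enantiomer that by the usual formyl C–H···O model leaves the Cα-Re face of the bound enal open. It should give aldehyde F2 by bonding first at the vinyl CH2 terminus (C2–C3) and then C4–C5 in the formyl-endo mode. Pinnick oxidation of aldehyde F2 (NaClO2, NaH2PO4, 2-methylbut-2-ene, t-BuOH/H2O) gives acid 19.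

Step 8. Lewis-acid-triggered Nazarov electrocyclisation or oligomerisation of the cross-conjugated dienone may outrun conjugate addition. The fallback sets out from 10, bypasses steps 7–9, and returns at 16. Nozaki–Hiyama–Kishi coupling of 10 with commercial methyl 5-oxopentanoate (CrCl2, NiCl2 cat., DMF) gives hydroxy ester F3 as a mixture at C1. Dess–Martin oxidation gives keto ester F4. CBS reduction as in step 9 gives (R)-hydroxy ester F5, and PPTS closes it to the C4-unsubstituted lactone F6. LDA then MeI (THF, −78 °C) methylates C4 and gives 16.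

Step 2. Carbon–carbon bond formation at the fully substituted enol ether carbon may stall, leading to protodesilylation, or methyl vinyl ketone may polymerise under TiCl4. The fallback sets out from 3 and returns at 5. MeLi (THF, 0 °C) cleaves the Si–O bond to give lithium enolate F7 with the double-bond position retained. Alkylation with commercial 1,3-dichlorobut-2-ene, an activated allylic chloride that enters anti to the C8 methyl, gives vinyl chloride F8. Hydrolysis of the vinyl chloride (conc. H2SO4, 0 °C; Wichterle sequence) unmasks the methyl ketone and gives 5.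

**Further compounds**
F1 | step 10 | tert-butyl({(2E)-5-[(1S,6R)-2-ethenyl-1,6-dimethylcyclohex-2-en-1-yl]-3-methylpent-2-en-1-yl}oxy)diphenylsilane | C=CC1=CCC[C@@H](C)[C@]1(C)CC/C(C)=C/CO[Si](c2ccccc2)(c3ccccc3)C(C)(C)C
F2 | step 10 | (1S,5S,6R,8aR)-5-{(3E)-5-[(tert-butyldiphenylsilyl)oxy]-3-methylpent-3-en-1-yl}-1,5,6-trimethyl-1,2,3,5,6,7,8,8a-octahydronaphthalene-1-carbaldehyde | O=C[C@@]1(C)CCC=C2[C@H]1CC[C@@H](C)[C@]2(C)CC/C(C)=C/CO[Si](c3ccccc3)(c4ccccc4)C(C)(C)C
F3 | step 8 | methyl 5-[(5R,6S)-6-{(3E)-5-[(tert-butyldiphenylsilyl)oxy]-3-methylpent-3-en-1-yl}-5,6-dimethylcyclohex-1-en-1-yl]-5-hydroxypentanoate (C1 epimers) | COC(=O)CCCC(O)C1=CCC[C@@H](C)[C@]1(C)CC/C(C)=C/CO[Si](c2ccccc2)(c3ccccc3)C(C)(C)C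
F4 | step 8 | methyl 5-[(5R,6S)-6-{(3E)-5-[(tert-butyldiphenylsilyl)oxy]-3-methylpent-3-en-1-yl}-5,6-dimethylcyclohex-1-en-1-yl]-5-oxopentanoate | COC(=O)CCCC(=O)C1=CCC[C@@H](C)[C@]1(C)CC/C(C)=C/CO[Si](c2ccccc2)(c3ccccc3)C(C)(C)C
F5 | step 8 | methyl (5R)-5-[(5R,6S)-6-{(3E)-5-[(tert-butyldiphenylsilyl)oxy]-3-methylpent-3-en-1-yl}-5,6-dimethylcyclohex-1-en-1-yl]-5-hydroxypentanoate | COC(=O)CCC[C@@H](O)C1=CCC[C@@H](C)[C@]1(C)CC/C(C)=C/CO[Si](c2ccccc2)(c3ccccc3)C(C)(C)C
F6 | step 8 | (6R)-6-[(5R,6S)-6-{(3E)-5-[(tert-butyldiphenylsilyl)oxy]-3-methylpent-3-en-1-yl}-5,6-dimethylcyclohex-1-en-1-yl]oxan-2-one | O=C1CCC[C@@H](O1)C2=CCC[C@@H](C)[C@]2(C)CC/C(C)=C/CO[Si](c3ccccc3)(c4ccccc4)C(C)(C)C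
F7 | step 2 | lithium (3R)-2,3-dimethylcyclohex-1-en-1-olate | C[C@@H]1CCCC(O[Li])=C1C
F8 | step 2 | (2S,3R)-2-(3-chlorobut-2-en-1-yl)-2,3-dimethylcyclohexan-1-one | O=C1CCC[C@@H](C)[C@]1(C)CC=C(C)Cl
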